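## The problem

Compound 14 is an open-chain depside: (E)-ferulic acid is esterified to the C2 hydroxyl of (R)-3-(3,4-dihydroxyphenyl)lactic acid, so a guaiacyl ring and a catechol ring sit at the two ends of one chain and no ring has to be built. C2 is the only stereocentre, and nothing else in the molecule can direct it, so its (R) configuration must come from a chiral starting material or a chiral catalyst. Once set, C2 is alpha to a carboxyl and carries an acyloxy group, which makes it prone to enolisation by base. The secondary ester joining the two halves cannot be told apart from a simple alkyl ester at C1 by saponification. The catechol oxidises easily, above all as its anion, and the ferulate alkene is reduced under hydrogenolysis conditions, isomerised by light and open to conjugate addition. Protecting groups must therefore leave under acid or buffered fluoride, and the closing steps must avoid base, hydrogen and strong nucleophiles. The enabling feature is that C3 is a methylene bound only to the catechol ring and to C2, while C2 carries the ester oxygen, C1 and one hydrogen. C1–C2(O)–C3 is thus the skeleton of pyruvic acid in its enol form, and the aryl–C3 bond together with the C2–H bond is what conjugate arylation and protonation of a 2-(feruloyloxy)acrylate would create.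

## Retrosynthesis

From 14 back to 13 and 12, no skeletal bond is cut. The bonds cut are the O–tert-butyl bond at C1, the two ketal C–O bonds on the catechol and the O–Si bond on the guaiacyl oxygen. A tert-butyl ester, an acetonide and an aryl silyl ether are chosen because all leave under acid or fluoride. Benzyl-type groups are excluded by the alkene and base-labile esters by the depside link. Fluoride is used first, so that 13 is still lipophilic and can be purified on silica. Acid comes last, so that only volatile co-products accompany the polar acid 14.

Compound 12 is cut at the bond between the catechol ring and C3 and at the C2–H bond, which leads to acrylate 6 and arylboronic acid 11. Cutting the ester C–O bond instead would leave a chiral aryl-lactate that still needs its own asymmetric synthesis. Cutting only C2–H and C3–H would demand a pyruvate that already carries the catechol ring. The chosen cut makes both partners achiral: 6 holds the whole ferulate and the three-carbon acid unit, and 11 is a simple arylboron reagent. The forward reaction must transfer the aryl group to the terminal acrylate carbon only, leave the ferulate alkene alone, and protonate the resulting enolate on one face.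

Compound 6 is cut at the enol O–acyl bond into acid chloride 5 and keto ester 4. Building the C=CH2 unit by olefination or elimination would cost extra steps, whereas the enol of 4 is available by simple deprotonation. Acid chloride 5 comes from the doubly silylated ferulate 2, made in one step from ferulic acid 1, and 4 comes from pyruvic acid 3 by esterification. The forward chemistry must form the acid chloride without free acid, so that the aryl silyl ether survives, and must acylate the enol on oxygen, not on carbon.

Compound 11 is cut at the C–B bond to aryllithium 9, via its borate complex 10, which comes from bromide 8 by halogen–metal exchange. Bromide 8 is the acetonide of 4-bromocatechol 7. The ketal is chosen because it tolerates the organolithium and the rhodium step and leaves in the same acid treatment as the tert-butyl ester.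

## Roads not taken

Alternative 1: The cut is the C=C bond of the ferulate. Vanillin A1 would be condensed with the malonic half ester A2 of the allyl-protected (R)-aryl-lactate in pyridine with piperidine (Knoevenagel–Doebner condensation with loss of water and carbon dioxide). This gives the tri-allyl compound A3, after which zerovalent palladium (Pd(PPh3)4 with an allyl acceptor) removes the three allyl groups.
- Merits: the guaiacol hydroxyl needs no protection, the (E) geometry is thermodynamically assured, and this condensation is well established for hydroxycinnamate esters of secondary alcohols.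
- Weak points: the step solves neither the stereocentre nor the aryl–C3 bond, so the (R)-lactate inside A2 must be bought in the unnatural series or made by a separate asymmetric step. The finished C2 centre, alpha to an ester and bearing an activated malonyl ester, sits for hours in warm amine base, where epimerisation and aminolysis can compete.
- Comparison: the key step of Alternative 1 is better precedented than that of the chosen plan. The chosen plan sets against this a shorter convergent assembly from three achiral commodity materials, in which the stereocentre and the aryl–C3 bond are made together under near-neutral conditions.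

Alternative 2: The cut is the C2–H and C3–H pair. The catechol-bearing keto ester A4 would be O-acylated with 5 to the (Z)-enol ester A5. Then [Rh(cod)(Et-DuPhos)]BF4, in the antipode that gives the (R) ester, with hydrogen would reduce the enol ester alkene to the tris-TBS tert-butyl ester A6.
- Merits: hydrogenation of 2-acyloxyacrylates with such catalysts is among the most dependable asymmetric reactions. Its sense of induction is predictable, it tolerates E/Z mixtures, and it is neutral.
- Weak points: A4 must first be made with the catechol already attached, which adds several steps. Hydrogen is used in the presence of the ferulate alkene, so over-reduction is possible when conversion is pushed, although the chelating enol ester reacts much faster.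
- Comparison: in predictability of the enantioselectivity Alternative 2 is better than the chosen plan. The chosen plan sets against this that no aryl-pyruvate synthesis is needed, that the C–C bond and the stereocentre are made in one step from pyruvate, and that no hydrogen comes near the cinnamate. Both plans face a chemoselectivity question of the same kind at the ferulate alkene.

Alternative 3: The cut is the C2–O bond with inversion. L-DOPA A7 would be diazotised with retention and allylated to the (S)-hydroxy ester A8. A Mitsunobu reaction with O-allyl ferulic acid A9 would give the tetra-allyl compound A10 with the (R) configuration, and Pd(PPh3)4 with an allyl acceptor would finish.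
- Merits: the stereocentre comes from a cheap natural amino acid, the inversion is stereospecific, every reaction is known, and one neutral deprotection ends the route.
- Weak points: diazotisation of a free catechol amino acid suffers from ring oxidation and nitrosation and usually forces earlier protection. The activated carbinol in A8 has a benzylic methylene next to it and can eliminate to the cinnamate. Any acyloxyphosphonium pathway erodes the inversion. Four allyl groups and stoichiometric phosphine oxide must be removed.
- Comparison: Alternative 3 carries less risk per step than the chosen plan. The chosen plan sets against this a shorter longest linear sequence, catalytic creation of the stereocentre from achiral materials, and access to either enantiomer by changing the ligand.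

Key step: step 6

Assumption: the sense of induction of the rhodium–BINAP protonation on an acyloxyacrylate cannot be predicted with confidence. The route is written with (S)-BINAP, and (R)-BINAP is used instead if the first run shows that it is the antipode leading to the (2R) ester.

## Route

Step 1
Reactants: 1 ferulic acid, (E)-3-(4-hydroxy-3-methoxyphenyl)prop-2-enoic acid
Product: 2 tert-butyldimethylsilyl (E)-3-{4-[(tert-butyldimethylsilyl)oxy]-3-methoxyphenyl}prop-2-enoate (bis-TBS ferulate)
Conditions: TBSCl (2.4 equiv), imidazole (5 equiv), DMF, 0 °C → rt; cold neutral work-up
Reagents that add atoms: tert-butyldimethylsilyl chloride, CC(C)(C)[Si](C)(C)Cl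
Why: Silylation of phenol and carboxylic acid with TBSCl/imidazole is standard. The silyl ester is kept on purpose, because step 3 converts it directly into the acid chloride, and the aryl silyl ether protects the guaiacyl oxygen through the acylation and the rhodium step.

Step 2
Reactants: 3 pyruvic acid, 2-oxopropanoic acid
Product: 4 tert-butyl pyruvate, tert-butyl 2-oxopropanoate
Conditions: tert-butyl 2,2,2-trichloroacetimidate (1.5 equiv), CH2Cl2/cyclohexane, rt; filtration, distillation
Reagents that add atoms: tert-butyl 2,2,2-trichloroacetimidate, CC(C)(C)OC(=N)C(Cl)(Cl)Cl
Why: Imidate esterification alkylates the carboxylic acid without strong acid or base, which suits an enolisable, self-condensing alpha-keto acid. The acid itself activates the imidate and trichloroacetamide precipitates.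

Step 3
Reactants: 2 bis-TBS ferulate; 4 tert-butyl pyruvate
Product: 6 tert-butyl 2-{[(E)-3-{4-[(tert-butyldimethylsilyl)oxy]-3-methoxyphenyl}prop-2-enoyl]oxy}prop-2-enoate, via O-TBS-feruloyl chloride 5 (not isolated)
Conditions: (COCl)2 (1.2 equiv), DMF (cat.), CH2Cl2, 0 °C → rt; evaporation; then 4 (1.5 equiv), Et3N (1.5 equiv), DMAP (cat.), CH2Cl2, −20 → 0 °C; BHT (trace) on storage
Reagents that add atoms: none
Why: A TBS ester reacts with the Vilsmeier chloroiminium salt from oxalyl chloride and DMF to give the acid chloride and TBSCl without free HCl, so the aryl silyl ether survives. Triethylamine then enolises keto ester 4 and the enol oxygen is acylated (O-acylation of a pyruvate ester to a 2-acyloxyacrylate), oxygen attack being favoured for a hard acyl chloride and a stabilised enolate. Acid chloride 5 has no alpha hydrogen and cannot form a ketene.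

Step 4
Reactants: 7 4-bromocatechol, 4-bromobenzene-1,2-diol
Product: 8 5-bromo-2,2-dimethyl-1,3-benzodioxole
Conditions: 2,2-dimethoxypropane (3 equiv), TsOH·H2O (cat.), toluene, reflux, MeOH removed (Soxhlet, 4 Å sieves)
Reagents that add atoms: 2,2-dimethoxypropane, COC(C)(C)OC
Why: Acid-catalysed transketalisation of a catechol gives the five-membered cyclic ketal once methanol is removed. The acetonide masks both phenols for the organolithium and rhodium steps and leaves later with aqueous acid.

Step 5
Reactants: 8 5-bromo-2,2-dimethyl-1,3-benzodioxole
Product: 11 (2,2-dimethyl-1,3-benzodioxol-5-yl)boronic acid, via aryllithium 9 (not isolated), via lithium aryltriisopropoxyborate 10 (not isolated)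
Conditions: n-BuLi (1.05 equiv), THF, −78 °C; B(OiPr)3 (1.3 equiv), −78 °C → rt; 1 M HCl, 0 °C, brief
Reagents that add atoms: triisopropyl borate, CC(C)OB(OC(C)C)OC(C)C; water, O
Why: Bromine–lithium exchange at −78 °C is faster than any attack on the ketal, the aryllithium is trapped by the borate ester as an ate complex, and brief cold dilute acid hydrolyses the boron–isopropoxy bonds without opening the acetonide (lithiation–borylation).

Step 6
Reactants: 6 tert-butyl 2-(4-O-TBS-feruloyloxy)acrylate; 11 (2,2-dimethyl-1,3-benzodioxol-5-yl)boronic acid
Product: 12 tert-butyl (2R)-2-{[(E)-3-{4-[(tert-butyldimethylsilyl)oxy]-3-methoxyphenyl}prop-2-enoyl]oxy}-3-(2,2-dimethyl-1,3-benzodioxol-5-yl)propanoate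
Conditions: Rh(acac)(C2H4)2 (3 mol %), (S)-BINAP (3.3 mol %), 11 (1.5 equiv), 2-methoxyphenol (1.2 equiv), 1,4-dioxane, 50 °C, argon, dark
Reagents that add atoms: none
Why: Proposed new method: the closest known reaction type is the rhodium–bisphosphine conjugate addition of arylboron reagents to 2-amidoacrylates and other 2-substituted acrylates with enantioselective protonation of the rhodium enolate by a phenol or an imide (Hayashi–Miyaura addition with protonation at the alpha carbon), and 2-acyloxyacrylates have not been used in it. Transmetalation of 11 to a rhodium aryloxide or acetylacetonate gives an aryl rhodium complex, which inserts the unhindered terminal C=C of 6 with the aryl group going to C3, so that the aryl–C3 bond forms and an oxa-pi-allyl rhodium enolate of the alpha-acyloxy ester results. 2-Methoxyphenol then protonates C2 of this enolate inside the BINAP pocket, releasing 12 and a rhodium aryloxide that re-enters transmetalation, and no ring is closed. The new stereocentre C2 is under catalyst control alone: the ferulate carbonyl can bind rhodium as the amide carbonyl does in dehydroalanines and as 2-acyloxyacrylates do in rhodium–bisphosphine hydrogenation, which should fix the enolate geometry and expose one face to the proton donor. The acyloxy group makes the acrylate more electrophilic than an amidoacrylate, so insertion should proceed at 50 °C, well below the temperatures that cinnamates need. Chemoselectivity for the terminal acrylate over the ferulate alkene rests on this difference, on the beta-aryl substituent of the ferulate and on its deactivation by the para-silyloxy and meta-methoxy donors, and a limited excess of 11 keeps a second arylation from competing. A phenol as the main proton donor in dry dioxane keeps unselective protonation by water low, and the near-neutral medium should leave the silyl ether, the acetonide, the tert-butyl ester and the new alpha stereocentre untouched.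

Step 7
Reactants: 12 fully protected depside
Product: 13 tert-butyl (2R)-3-(2,2-dimethyl-1,3-benzodioxol-5-yl)-2-{[(E)-3-(4-hydroxy-3-methoxyphenyl)prop-2-enoyl]oxy}propanoate
Conditions: TBAF (1.1 equiv), AcOH (1.5 equiv), THF, 0 °C; silica chromatography
Reagents that add atoms: none
Why: Fluoride cleaves the aryl O–Si bond rapidly (desilylation driven by the Si–F bond). Acetic acid buffers the basicity of fluoride and phenoxide, so the alpha-acyloxy stereocentre and both esters see no base, and the tert-butyl ester and acetonide are inert.

Step 8
Reactants: 13 phenol with tert-butyl ester and acetonide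
Product: 14 (2R)-3-(3,4-dihydroxyphenyl)-2-{[(E)-3-(4-hydroxy-3-methoxyphenyl)prop-2-enoyl]oxy}propanoic acid (target)
Conditions: TFA/H2O (9:1), 0 °C → rt, dark, argon; evaporation; reversed-phase chromatography
Reagents that add atoms: none
Why: Aqueous trifluoroacetic acid cleaves the tert-butyl ester by alkyl–oxygen fission and hydrolyses the catechol ketal in one operation (acidolysis), leaving only volatile co-products. The secondary cinnamate ester, the (E)-alkene and the C2 stereocentre are stable to acid at room temperature, and water captures the tert-butyl cation.

## Compound list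

1 | ferulic acid, (E)-3-(4-hydroxy-3-methoxyphenyl)prop-2-enoic acid | COc1cc(/C=C/C(=O)O)ccc1O | starting material
2 | tert-butyldimethylsilyl (E)-3-{4-[(tert-butyldimethylsilyl)oxy]-3-methoxyphenyl}prop-2-enoate | COc1cc(/C=C/C(=O)O[Si](C)(C)C(C)(C)C)ccc1O[Si](C)(C)C(C)(C)C | intermediate
3 | pyruvic acid | CC(=O)C(=O)O | starting material
4 | tert-butyl 2-oxopropanoate (tert-butyl pyruvate) | CC(=O)C(=O)OC(C)(C)C | intermediate
5 | (E)-3-{4-[(tert-butyldimethylsilyl)oxy]-3-methoxyphenyl}prop-2-enoyl chloride | COc1cc(/C=C/C(=O)Cl)ccc1O[Si](C)(C)C(C)(C)C | intermediate (not isolated)
6 | tert-butyl 2-{[(E)-3-{4-[(tert-butyldimethylsilyl)oxy]-3-methoxyphenyl}prop-2-enoyl]oxy}prop-2-enoate | C=C(OC(=O)/C=C/c1ccc(O[Si](C)(C)C(C)(C)C)c(OC)c1)C(=O)OC(C)(C)C | intermediate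
7 | 4-bromocatechol, 4-bromobenzene-1,2-diol | Oc1ccc(Br)cc1O | starting material
8 | 5-bromo-2,2-dimethyl-1,3-benzodioxole | CC1(C)Oc2ccc(Br)cc2O1 | intermediate
9 | (2,2-dimethyl-1,3-benzodioxol-5-yl)lithium | [Li]c1ccc2OC(C)(C)Oc2c1 | intermediate (not isolated)
10 | lithium (2,2-dimethyl-1,3-benzodioxol-5-yl)tri(propan-2-yloxy)borate | CC(C)O[B-](OC(C)C)(OC(C)C)c1ccc2OC(C)(C)Oc2c1.[Li+] | intermediate (not isolated)
11 | (2,2-dimethyl-1,3-benzodioxol-5-yl)boronic acid | CC1(C)Oc2ccc(B(O)O)cc2O1 | intermediate
12 | tert-butyl (2R)-2-{[(E)-3-{4-[(tert-butyldimethylsilyl)oxy]-3-methoxyphenyl}prop-2-enoyl]oxy}-3-(2,2-dimethyl-1,3-benzodioxol-5-yl)propanoate | COc1cc(/C=C/C(=O)O[C@H](Cc2ccc3OC(C)(C)Oc3c2)C(=O)OC(C)(C)C)ccc1O[Si](C)(C)C(C)(C)C | intermediate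
13 | tert-butyl (2R)-3-(2,2-dimethyl-1,3-benzodioxol-5-yl)-2-{[(E)-3-(4-hydroxy-3-methoxyphenyl)prop-2-enoyl]oxy}propanoate | COc1cc(/C=C/C(=O)O[C@H](Cc2ccc3OC(C)(C)Oc3c2)C(=O)OC(C)(C)C)ccc1O | intermediate
14 | (2R)-3-(3,4-dihydroxyphenyl)-2-{[(E)-3-(4-hydroxy-3-methoxyphenyl)prop-2-enoyl]oxy}propanoic acid | COc1cc(/C=C/C(=O)O[C@H](Cc2ccc(O)c(O)c2)C(=O)O)ccc1O | target

## Step count and risks

Total step count: 8. Longest linear sequence: 5 steps (steps 1, 3, 6, 7, 8 from ferulic acid; the branches from pyruvic acid and from 4-bromocatechol are equally long).

**Step 6 (key step, new method).**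
- What may go wrong: weak or reversed facial selectivity in the protonation, since the acyloxy chelate may organise the enolate less firmly than an amide. Also competing arylation of the ferulate alkene, beta-hydride elimination from the rhodium enolate to a Heck-type dehydro product, protodeboronation of the electron-rich boronic acid, and acyl transfer from the activated enol ester to the phenol.
- Fallback (known chemistry): it sets out from 8 and 2 and returns at 12. Bromide 8 is converted with Mg in THF into (2,2-dimethyl-1,3-benzodioxol-5-yl)magnesium bromide F1. F1 opens tert-butyl (R)-glycidate F2, taken as a purchased reagent, at its CH2 terminus under CuBr·SMe2 catalysis at −30 °C. This gives tert-butyl (2R)-3-(2,2-dimethyl-1,3-benzodioxol-5-yl)-2-hydroxypropanoate F3 with the epoxide configuration at C2 untouched. F3 is acylated with acid chloride 5, generated from 2 as in step 3, using Et3N and catalytic DMAP in CH2Cl2 at 0 °C, to give 12. This rescue gives up the key disconnection. It also supplies authentic (2R)-12 for assigning the sense of induction of the rhodium step.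

**Step 3.**
- What may go wrong: C-acylation or base-induced self-condensation of the pyruvate ester instead of O-acylation, and radical polymerisation of the acyloxyacrylate on concentration.
- Fallback: it sets out from 4 and returns at 6. Keto ester 4 is first converted with Me3SiCl and Et3N into the isolable enol silane tert-butyl 2-[(trimethylsilyl)oxy]prop-2-enoate F4. F4 is then O-acylated with 5 under CuCl promotion, so that enolisation and acylation are separated and no amine base meets the acid chloride.

**Step 5.**
- What may go wrong: alkylation of the aryllithium by the 1-bromobutane formed in the exchange, and protodeboronation or ketal opening during the acidic work-up.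
- Fallback: it sets out from 8 and returns at 11. Miyaura borylation of 8 with bis(pinacolato)diboron, PdCl2(dppf) and KOAc in dioxane at 80 °C gives 2-(2,2-dimethyl-1,3-benzodioxol-5-yl)-4,4,5,5-tetramethyl-1,3,2-dioxaborolane F5. Its pinacol is removed oxidatively with NaIO4 and NH4OAc in aqueous acetone to give 11.

**Step 8.**
- What may go wrong: Friedel–Crafts tert-butylation of the electron-rich catechol and guaiacyl rings by the tert-butyl cation, and slow acid hydrolysis of the depside ester if the reaction is prolonged to complete ketal cleavage.
- Fallback: it sets out from 13 and returns at 14. Me3SiOTf with 2,6-lutidine in CH2Cl2 at 0 °C converts the tert-butyl ester into a silyl ester while the base takes up the proton released with isobutene. Aqueous work-up gives (2R)-3-(2,2-dimethyl-1,3-benzodioxol-5-yl)-2-{[(E)-3-(4-hydroxy-3-methoxyphenyl)prop-2-enoyl]oxy}propanoic acid F6. A short treatment of F6 with TFA/H2O, now free of any tert-butyl source, removes the acetonide and gives 14.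

## Further compounds

F1 | step 6 | (2,2-dimethyl-1,3-benzodioxol-5-yl)magnesium bromide | Br[Mg]c1ccc2OC(C)(C)Oc2c1
F2 | step 6 | tert-butyl (2R)-oxirane-2-carboxylate (tert-butyl (R)-glycidate) | CC(C)(C)OC(=O)[C@H]1CO1
F3 | step 6 | tert-butyl (2R)-3-(2,2-dimethyl-1,3-benzodioxol-5-yl)-2-hydroxypropanoate | O[C@H](Cc1ccc2OC(C)(C)Oc2c1)C(=O)OC(C)(C)C
F4 | step 3 | tert-butyl 2-[(trimethylsilyl)oxy]prop-2-enoate | C=C(O[Si](C)(C)C)C(=O)OC(C)(C)C
F5 | step 5 | 2-(2,2-dimethyl-1,3-benzodioxol-5-yl)-4,4,5,5-tetramethyl-1,3,2-dioxaborolane | CC1(C)Oc2ccc(B3OC(C)(C)C(C)(C)O3)cc2O1
F6 | step 8 | (2R)-3-(2,2-dimethyl-1,3-benzodioxol-5-yl)-2-{[(E)-3-(4-hydroxy-3-methoxyphenyl)prop-2-enoyl]oxy}propanoic acid | COc1cc(/C=C/C(=O)O[C@H](Cc2ccc3OC(C)(C)Oc3c2)C(=O)O)ccc1O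
A1 | alternative 1 | vanillin, 4-hydroxy-3-methoxybenzaldehyde | COc1cc(C=O)ccc1O
A2 | alternative 1 | 3-{[(2R)-1-(allyloxy)-3-[3,4-bis(allyloxy)phenyl]-1-oxopropan-2-yl]oxy}-3-oxopropanoic acid (malonic half ester) | O=C(O)CC(=O)O[C@H](Cc1ccc(OCC=C)c(OCC=C)c1)C(=O)OCC=C
A3 | alternative 1 | allyl (2R)-3-[3,4-bis(allyloxy)phenyl]-2-{[(E)-3-(4-hydroxy-3-methoxyphenyl)prop-2-enoyl]oxy}propanoate | COc1cc(/C=C/C(=O)O[C@H](Cc2ccc(OCC=C)c(OCC=C)c2)C(=O)OCC=C)ccc1O
A4 | alternative 2 | tert-butyl 3-{3,4-bis[(tert-butyldimethylsilyl)oxy]phenyl}-2-oxopropanoate | CC(C)(C)OC(=O)C(=O)Cc1ccc(O[Si](C)(C)C(C)(C)C)c(O[Si](C)(C)C(C)(C)C)c1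
A5 | alternative 2 | tert-butyl (Z)-3-{3,4-bis[(tert-butyldimethylsilyl)oxy]phenyl}-2-{[(E)-3-{4-[(tert-butyldimethylsilyl)oxy]-3-methoxyphenyl}prop-2-enoyl]oxy}prop-2-enoate | COc1cc(/C=C/C(=O)O/C(=C\c2ccc(O[Si](C)(C)C(C)(C)C)c(O[Si](C)(C)C(C)(C)C)c2)C(=O)OC(C)(C)C)ccc1O[Si](C)(C)C(C)(C)C
A6 | alternative 2 | tert-butyl (2R)-3-{3,4-bis[(tert-butyldimethylsilyl)oxy]phenyl}-2-{[(E)-3-{4-[(tert-butyldimethylsilyl)oxy]-3-methoxyphenyl}prop-2-enoyl]oxy}propanoate | COc1cc(/C=C/C(=O)O[C@H](Cc2ccc(O[Si](C)(C)C(C)(C)C)c(O[Si](C)(C)C(C)(C)C)c2)C(=O)OC(C)(C)C)ccc1O[Si](C)(C)C(C)(C)C
A7 | alternative 3 | L-DOPA, (2S)-2-amino-3-(3,4-dihydroxyphenyl)propanoic acid | N[C@@H](Cc1ccc(O)c(O)c1)C(=O)O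
A8 | alternative 3 | allyl (2S)-3-[3,4-bis(allyloxy)phenyl]-2-hydroxypropanoate | O[C@@H](Cc1ccc(OCC=C)c(OCC=C)c1)C(=O)OCC=C
A9 | alternative 3 | (E)-3-[4-(allyloxy)-3-methoxyphenyl]prop-2-enoic acid | COc1cc(/C=C/C(=O)O)ccc1OCC=C
A10 | alternative 3 | allyl (2R)-2-{[(E)-3-[4-(allyloxy)-3-methoxyphenyl]prop-2-enoyl]oxy}-3-[3,4-bis(allyloxy)phenyl]propanoate | COc1cc(/C=C/C(=O)O[C@H](Cc2ccc(OCC=C)c(OCC=C)c2)C(=O)OCC=C)ccc1OCC=C
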